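**Retrosynthetic overview**
1. The oxirane is installed last, by peripheral epoxidation of the 4E-alkene of the ten-membered dienolide 20.
2. The ten-membered ring of 20 comes from a five-carbon radical ring expansion (5 → 10) of the β-stannyl cyclopentanone 19. This step forms C1–C10, cleaves C1–C5, and creates the 4E-alkene and the C10 acetoxy quaternary centre.
3. 19 comes from conjugate stannylation of 3-methylcyclopentenone and aldol–lactonisation with hydroxybutenolide 14, which forms C5–C6 and closes the butenolide.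
4. 14 comes from singlet-oxygen oxidation of a 2-silyl-3,4-disubstituted furan built from furan-3-ylmethanol, DMF, acetone (asymmetric aldol sets C8), tigloyl chloride and Ac2O.
5. Ring order: furan (purchased) → butenolide → ten-membered carbocycle (by ring expansion of the cyclopentanone) → oxirane.

Assumption: germacrane numbering is used for the ring atoms (C1 ketone, C4–C5 oxirane, C6 lactone CH–O, C7=C11, C8 tiglate, C10 acetate, C12 lactone C=O, C13 CH2OAc); the target is the (4R,5R,6S,8S,10R) isomer of the SMILES, and centres that are destroyed later are carried as mixtures.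

Step 1
Reactants: 1 furan-3-ylmethanol
Product: 3 [2-(tert-butyldimethylsilyl)furan-3-yl]methanol, via O-silyl ether 2 (not isolated)
Conditions: n-BuLi (1.05 equiv), THF, −78 °C; TBSCl, 0 °C; then n-BuLi (1.2 equiv), HMPA, −78 to −20 °C; aq NH4Cl
Reagents that add atoms: tert-butyldimethylsilyl chloride, CC(C)(C)[Si](C)(C)Cl
Why: O-silylation, then C2-lithiation (α to the ring oxygen, ortho to CH2O) triggers a retro-[1,4]-Brook O→C silyl shift; the C2 silyl group later blocks C2, allows C4-lithiation and fixes the butenolide regiochemistry.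

Step 2
Reactants: 3 [2-(tert-butyldimethylsilyl)furan-3-yl]methanol
Product: 5 5-(tert-butyldimethylsilyl)-4-(hydroxymethyl)furan-3-carbaldehyde, via dilithio furan 4 (not isolated)
Conditions: n-BuLi (2.2 equiv), DME, 0 °C; DMF, −78 to 0 °C; aq NH4Cl
Reagents that add atoms: N,N-dimethylformamide, CN(C)C=O
Why: Alkoxide-directed ortho-lithiation goes to C4 because C2 is blocked, and the aryllithium is formylated by DMF (Bouveault formylation).

Step 3
Reactants: 5 5-(tert-butyldimethylsilyl)-4-(hydroxymethyl)furan-3-carbaldehyde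
Product: 6 [2-(tert-butyldimethylsilyl)-4-formylfuran-3-yl]methyl acetate
Conditions: Ac2O, pyridine, DMAP (cat.), CH2Cl2, 0 °C
Reagents that add atoms: acetic anhydride, CC(=O)OC(C)=O
Why: Standard DMAP-catalysed O-acetylation of the primary alcohol installs the C13 acetate of the target.

Step 4
Reactants: 6 [2-(tert-butyldimethylsilyl)-4-formylfuran-3-yl]methyl acetate; 7 acetone
Product: 8 [2-(tert-butyldimethylsilyl)-4-[(1S)-1-hydroxy-3-oxobutyl]furan-3-yl]methyl acetate
Conditions: (R)-N-[(1R,2R)-2-hydroxy-1,2-diphenylethyl]pyrrolidine-2-carboxamide (D-prolinamide, 10 mol %), acetone (solvent), −25 °C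
Reagents that add atoms: none
Why: Enamine-catalysed direct asymmetric aldol (List–Barbas type) of acetone; the D-series catalyst delivers the (S)-carbinol (C8, the target's 8S), as the L-series gives R with aryl aldehydes.

Step 5
Reactants: 8 [2-(tert-butyldimethylsilyl)-4-[(1S)-1-hydroxy-3-oxobutyl]furan-3-yl]methyl acetate; 9 (2E)-2-methylbut-2-enoyl chloride
Product: 10 (1S)-1-[4-(acetoxymethyl)-5-(tert-butyldimethylsilyl)furan-3-yl]-3-oxobutyl (2E)-2-methylbut-2-enoate
Conditions: pyridine, DMAP (cat.), CH2Cl2, −20 to 0 °C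
Reagents that add atoms: none
Why: Acylation of the secondary alcohol with the acid chloride installs the tiglate with retention at C8; cold, weakly basic conditions avoid E1cB loss of the β-acyloxy group.

Step 6
Reactants: 10 (1S)-1-[4-(acetoxymethyl)-5-(tert-butyldimethylsilyl)furan-3-yl]-3-oxobutyl (2E)-2-methylbut-2-enoate
Product: 11 (1S)-3-acetoxy-1-[4-(acetoxymethyl)-5-(tert-butyldimethylsilyl)furan-3-yl]but-3-en-1-yl (2E)-2-methylbut-2-enoate
Conditions: KHMDS (1.1 equiv), THF, −78 °C, 10 min; Ac2O (3 equiv), −78 to −40 °C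
Reagents that add atoms: acetic anhydride, CC(=O)OC(C)=O
Why: Kinetic deprotonation of the methyl ketone at CH3 and O-acylation of the potassium enolate give the terminal enol acetate, which carries the future C10 oxygen as its acetate.

Step 7
Reactants: 11 (1S)-3-acetoxy-1-[4-(acetoxymethyl)-5-(tert-butyldimethylsilyl)furan-3-yl]but-3-en-1-yl (2E)-2-methylbut-2-enoate
Product: 14 (1S)-3-acetoxy-1-[4-(acetoxymethyl)-2-hydroxy-5-oxo-2,5-dihydrofuran-3-yl]but-3-en-1-yl (2E)-2-methylbut-2-enoate, via furan endoperoxide 12 (not isolated), via silyl ester 13 (not isolated)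
Conditions: O2, rose bengal (cat.), hν (visible), CH2Cl2–MeOH, −78 °C; then H2O, rt
Reagents that add atoms: dioxygen, O=O; water, O
Why: Singlet-oxygen [4+2] photooxygenation of the 2-silylfuran, C→O silyl migration and hydrolysis give the γ-hydroxybutenolide regiospecifically (C=O at the former C–Si carbon = C12, hemiacetal carbon = C6); the electron-poor tiglate and the enol acetate are far less reactive.

Step 8
Reactants: 14 (1S)-3-acetoxy-1-[4-(acetoxymethyl)-2-hydroxy-5-oxo-2,5-dihydrofuran-3-yl]but-3-en-1-yl (2E)-2-methylbut-2-enoate; 15 3-methylcyclopent-2-en-1-one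
Product: 19 (1S)-3-acetoxy-1-[(2R)-4-(acetoxymethyl)-2-[(1S,2S)-2-methyl-5-oxo-2-(trimethylstannyl)cyclopentyl]-5-oxo-2,5-dihydrofuran-3-yl]but-3-en-1-yl (2E)-2-methylbut-2-enoate, via lithium enolate 16 (not isolated), via lithium carboxylate 17 (not isolated), via aldol hydroxy acid 18 (not isolated)
Conditions: (Me3Sn)2, MeLi, THF, −20 °C; 15, −78 °C (gives 16, 2 equiv); separately 14, LiHMDS (1.0 equiv), THF, −78 °C (gives 17); combine, −78 °C, 1 h; AcOH; then aq citric acid (pH 3), rt
Reagents that add atoms: trimethylstannyllithium, [Li][Sn](C)(C)C (generated from hexamethylditin, C[Sn](C)(C)[Sn](C)(C)C, and MeLi)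
Why: Michael addition of Me3SnLi gives the regiodefined enolate, which adds (Zimmerman–Traxler aldol) to the Li-chelated s-cis (Z)-formylacrylate anti to the C–Sn bond (2,3-trans); the C8 centre, locked by A(1,3) strain against C13, exposes the face syn to its acyloxy group and so sets C6 (R in 19, the target's 6S), and acid lactonises the γ-hydroxy acid; both 2,3-trans diastereomers from racemic 16 are usable because C4 and C5 become sp2 in step 9.

Step 9
Reactants: 19 (1S)-3-acetoxy-1-[(2R)-4-(acetoxymethyl)-2-[(1S,2S)-2-methyl-5-oxo-2-(trimethylstannyl)cyclopentyl]-5-oxo-2,5-dihydrofuran-3-yl]but-3-en-1-yl (2E)-2-methylbut-2-enoate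
Product: 20 (4E,6R,8S,10R)-10,13-diacetoxy-1-oxo-8-[(2E)-2-methylbut-2-enoyloxy]germacra-4,7(11)-dien-12,6-olide
Conditions: Fe(acac)3 (2.2 equiv), PhSiH3 (1.5 equiv, slow addition), EtOH–THF 3:1, 0.005 M, 50 °C
Reagents that add atoms: none
Why: Proposed new method: Fe–H hydrogen-atom transfer (Mukaiyama type) to the enol acetate gives the tertiary α-acetoxy radical at C10, which adds reversibly to the cyclopentanone carbonyl (seven-membered closure, pre-organised by the cis-disposed butenolide substituents), and the alkoxyl radical is drained irreversibly by β-scission of C1–C5 with loss of Me3Sn• antiperiplanar across C4–C5 (2,3-trans gives the 4E-alkene), so the net result is a β-stannyl-terminated Dowd–Beckwith-type five-carbon ring expansion; C10 (R) is set in the C–C bond formation through a twist-chair in which C8–O lies in the butenolide plane and the acetoxy group sits pseudo-equatorial (8,10-syn), a modest preference; the closest known reactions are Fe-mediated HAT-initiated alkene-to-ketone radical cyclisation and tin-hydride-mediated radical ring expansion of 3-stannylcycloalkanones bearing ω-haloalkyl chains.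

Step 10
Reactants: 20 (4E,6R,8S,10R)-10,13-diacetoxy-1-oxo-8-[(2E)-2-methylbut-2-enoyloxy]germacra-4,7(11)-dien-12,6-olide
Product: 21 (4R,5R,6S,8S,10R)-10,13-diacetoxy-4,5-epoxy-1-oxo-8-[(2E)-2-methylbut-2-enoyloxy]germacr-7(11)-en-12,6-olide
Conditions: mCPBA (1.2 equiv), NaHCO3, CH2Cl2, 0 °C
Reagents that add atoms: 3-chloroperoxybenzoic acid, OOC(=O)c1cccc(Cl)c1
Why: Prilezhaev epoxidation of the only electron-rich alkene; in the A(1,3)-locked conformer (H6 eclipsing the C4 methyl side) the ring chain through C7 covers one face, so the peracid attacks the exterior face anti to C7 and gives the 4R,5R oxirane (threo to C6–O).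

**Compound list**
1 | furan-3-ylmethanol | OCc1ccoc1 | starting material
2 | tert-butyl(furan-3-ylmethoxy)dimethylsilane | CC(C)(C)[Si](C)(C)OCc1ccoc1 | intermediate
3 | [2-(tert-butyldimethylsilyl)furan-3-yl]methanol | OCc1ccoc1[Si](C)(C)C(C)(C)C | intermediate
4 | lithium [2-(tert-butyldimethylsilyl)-4-lithiofuran-3-yl]methanolate | [Li]OCc1c([Li])coc1[Si](C)(C)C(C)(C)C | intermediate
5 | 5-(tert-butyldimethylsilyl)-4-(hydroxymethyl)furan-3-carbaldehyde | OCc1c(C=O)coc1[Si](C)(C)C(C)(C)C | intermediate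
6 | [2-(tert-butyldimethylsilyl)-4-formylfuran-3-yl]methyl acetate | CC(=O)OCc1c(C=O)coc1[Si](C)(C)C(C)(C)C | intermediate
7 | acetone | CC(C)=O | starting material
8 | [2-(tert-butyldimethylsilyl)-4-[(1S)-1-hydroxy-3-oxobutyl]furan-3-yl]methyl acetate | O[C@@H](CC(C)=O)c1coc([Si](C)(C)C(C)(C)C)c1COC(C)=O | intermediate
9 | (2E)-2-methylbut-2-enoyl chloride (tigloyl chloride) | C/C=C(\C)C(Cl)=O | starting material
10 | (1S)-1-[4-(acetoxymethyl)-5-(tert-butyldimethylsilyl)furan-3-yl]-3-oxobutyl (2E)-2-methylbut-2-enoate | C/C=C(\C)C(=O)O[C@@H](CC(C)=O)c1coc([Si](C)(C)C(C)(C)C)c1COC(C)=O | intermediate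
11 | (1S)-3-acetoxy-1-[4-(acetoxymethyl)-5-(tert-butyldimethylsilyl)furan-3-yl]but-3-en-1-yl (2E)-2-methylbut-2-enoate | C/C=C(\C)C(=O)O[C@@H](CC(=C)OC(C)=O)c1coc([Si](C)(C)C(C)(C)C)c1COC(C)=O | intermediate
12 | furan endoperoxide of 11 (1-silyl-2,3,7-trioxabicyclo[2.2.1]hept-5-ene; bridgehead centres as a mixture) | C/C=C(\C)C(=O)O[C@@H](CC(=C)OC(C)=O)C1=C(COC(C)=O)C2([Si](C)(C)C(C)(C)C)OOC1O2 | intermediate
13 | tert-butyldimethylsilyl (2Z)-2-(acetoxymethyl)-3-formyl-4-[(2E)-2-methylbut-2-enoyloxy]-6-acetoxyhepta-2,6-dienoate, 4S | C/C=C(\C)C(=O)O[C@@H](CC(=C)OC(C)=O)/C(C=O)=C(\COC(C)=O)C(=O)O[Si](C)(C)C(C)(C)C | intermediate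
14 | (1S)-3-acetoxy-1-[4-(acetoxymethyl)-2-hydroxy-5-oxo-2,5-dihydrofuran-3-yl]but-3-en-1-yl (2E)-2-methylbut-2-enoate (hemiacetal carbon as a mixture) | C/C=C(\C)C(=O)O[C@@H](CC(=C)OC(C)=O)C1=C(COC(C)=O)C(=O)OC1O | intermediate
15 | 3-methylcyclopent-2-en-1-one | CC1=CC(=O)CC1 | starting material
16 | lithium 3-methyl-3-(trimethylstannyl)cyclopent-1-en-1-olate (racemic) | [Li]OC1=CC(C)([Sn](C)(C)C)CC1 | intermediate
17 | lithium carboxylate of ring-opened 14, (2Z,4S)-formylacrylate form | C/C=C(\C)C(=O)O[C@@H](CC(=C)OC(C)=O)/C(C=O)=C(\COC(C)=O)C(=O)O[Li] | intermediate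
18 | aldol hydroxy acid: (2E)-acid with (R)-CH(OH) at C6 bearing the (1S,2S)-2-methyl-5-oxo-2-(trimethylstannyl)cyclopentyl group, 8S | C/C=C(\C)C(=O)O[C@@H](CC(=C)OC(C)=O)/C(=C(\COC(C)=O)C(=O)O)[C@H](O)[C@H]1C(=O)CC[C@]1(C)[Sn](C)(C)C | intermediate
19 | (1S)-3-acetoxy-1-[(2R)-4-(acetoxymethyl)-2-[(1S,2S)-2-methyl-5-oxo-2-(trimethylstannyl)cyclopentyl]-5-oxo-2,5-dihydrofuran-3-yl]but-3-en-1-yl (2E)-2-methylbut-2-enoate (major diastereomer; the other 2,3-trans cyclopentyl diastereomer converges) | C/C=C(\C)C(=O)O[C@@H](CC(=C)OC(C)=O)C1=C(COC(C)=O)C(=O)O[C@@H]1[C@H]2C(=O)CC[C@]2(C)[Sn](C)(C)C | intermediate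
20 | (4E,6R,8S,10R)-10,13-diacetoxy-1-oxo-8-[(2E)-2-methylbut-2-enoyloxy]germacra-4,7(11)-dien-12,6-olide | C/C=C(\C)C(=O)O[C@H]1C[C@@](C)(OC(C)=O)C(=O)CC/C(C)=C/[C@H]2OC(=O)C(COC(C)=O)=C12 | intermediate
21 | (4R,5R,6S,8S,10R)-10,13-diacetoxy-4,5-epoxy-1-oxo-8-[(2E)-2-methylbut-2-enoyloxy]germacr-7(11)-en-12,6-olide (CNP0175424.1) | C/C=C(\C)C(=O)O[C@H]1C[C@@](C)(OC(C)=O)C(=O)CC[C@@]2(C)O[C@@H]2[C@H]2OC(=O)C(COC(C)=O)=C12 | target

**Step count**
Total steps: 10. Longest linear sequence: 10 (1 → 21); 7, 9 and 15 enter directly in steps 4, 5 and 8.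

**Three steps most likely to fail**

Step 9 (the new ring expansion). The seven-membered radical closure onto the ketone may be too slow, which would give simple reduction of the enol acetate or 1,5-H transfer from C6–H. The C10 selectivity is only a model-based prediction (about 3:1 expected), and the tin-bearing diastereomers may differ in rate. The fallback uses known reactions only, sets out from ketone 10 and comes back at 20. Kinetic enolisation of 10 and trapping with PhNTf2 (KHMDS, THF, −78 °C) gives the enol triflate F1. Photooxygenation as in step 7 gives the hydroxybutenolide triflate F2. The stannylation/aldol–lactonisation of step 8 with 15 gives the stannyl ketone F3. An intramolecular Nozaki–Hiyama–Kishi alkenylation of the cyclopentanone (CrCl2, NiCl2 cat., DMSO–THF) closes the seven-membered ring to the tricyclic tertiary allylic alcohol F4 (C1 carbinol as a mixture). The established oxidative 1,4-fragmentation of a γ-stannyl alcohol (Pb(OAc)4, CH2Cl2, 0 °C) then expands the ring to the exo-methylene enone F5 with the 4E-alkene. Mukaiyama-type Mn hydration of the enone (Mn(dpm)3 cat., PhSiH3, O2, i-PrOH, then P(OEt)3) gives the tertiary ketol F6 by peripheral attack, and acetylation of the tertiary alcohol (Ac2O, Sc(OTf)3 cat., MeCN, −20 °C) gives 20.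

Step 8 (three-component coupling). Both partners are hindered (enolate carbon next to a quaternary centre, aldehyde on a tetrasubstituted alkene), so retro-aldol, acyl transfer to the aldolate, or a poor ratio at C6 are possible. The fallback sets out from 14 and the enolate 16 and comes back at 19; it replaces the basic aldol by a Lewis-acid substitution at the lactol carbon. Enolate 16 is quenched with TMSCl to give the silyl enol ether F7. 14 is acetylated (Ac2O, pyridine, 0 °C) to the γ-acetoxybutenolide F8. Mukaiyama-type coupling of F7 with the oxocarbenium ion from F8 (TMSOTf cat., CH2Cl2, −78 °C) forms C5–C6 directly on the closed butenolide, again anti to the C–Sn bond and under the same A(1,3) control from C8, without any alkoxide intermediate.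

Step 6 (kinetic enol acetate). Deprotonation at C9 would eliminate the tiglate, and the enolate could attack the tiglate carbonyl. The fallback sets out from aldehyde 6 and comes back at 11; it builds the enol acetate from an alkyne instead of an enolate. Catalytic asymmetric propargylation of 6 (propargyl bromide, Cr(III)/chiral bis(oxazolinyl)carbazole cat., Mn, TMSCl, then mild desilylation) gives the homopropargylic alcohol F9. Tigloylation with 9 (pyridine, DMAP, 0 °C) gives the alkynyl tiglate F10. Ru-catalysed Markovnikov addition of acetic acid to the terminal alkyne ([Ru(p-cymene)Cl2]2, P(2-furyl)3, Na2CO3, AcOH, toluene, 50 °C) gives 11.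

**Further compounds**
F1 | step 9 | (1S)-1-[4-(acetoxymethyl)-5-(tert-butyldimethylsilyl)furan-3-yl]-3-(trifluoromethanesulfonyloxy)but-3-en-1-yl (2E)-2-methylbut-2-enoate | C/C=C(\C)C(=O)O[C@@H](CC(=C)OS(=O)(=O)C(F)(F)F)c1coc([Si](C)(C)C(C)(C)C)c1COC(C)=O
F2 | step 9 | (1S)-1-[4-(acetoxymethyl)-2-hydroxy-5-oxo-2,5-dihydrofuran-3-yl]-3-(trifluoromethanesulfonyloxy)but-3-en-1-yl (2E)-2-methylbut-2-enoate | C/C=C(\C)C(=O)O[C@@H](CC(=C)OS(=O)(=O)C(F)(F)F)C1=C(COC(C)=O)C(=O)OC1O
F3 | step 9 | (1S)-1-[(2R)-4-(acetoxymethyl)-2-[(1S,2S)-2-methyl-5-oxo-2-(trimethylstannyl)cyclopentyl]-5-oxo-2,5-dihydrofuran-3-yl]-3-(trifluoromethanesulfonyloxy)but-3-en-1-yl (2E)-2-methylbut-2-enoate | C/C=C(\C)C(=O)O[C@@H](CC(=C)OS(=O)(=O)C(F)(F)F)C1=C(COC(C)=O)C(=O)O[C@@H]1[C@H]2C(=O)CC[C@]2(C)[Sn](C)(C)C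
F4 | step 9 | 13-acetoxy-1-hydroxy-8-[(2E)-2-methylbut-2-enoyloxy]-4-(trimethylstannyl)guaia-7(11),10(14)-dien-12,6-olide (5/7/5 tricycle, C1 carbinol as a mixture) | C/C=C(\C)C(=O)O[C@H]1CC(=C)C2(O)CC[C@](C)([Sn](C)(C)C)[C@H]2[C@H]2OC(=O)C(COC(C)=O)=C12
F5 | step 9 | (4E,6R,8S)-13-acetoxy-1-oxo-8-[(2E)-2-methylbut-2-enoyloxy]germacra-4,7(11),10(14)-trien-12,6-olide | C/C=C(\C)C(=O)O[C@H]1CC(=C)C(=O)CC/C(C)=C/[C@H]2OC(=O)C(COC(C)=O)=C12
F6 | step 9 | (4E,6R,8S,10R)-13-acetoxy-10-hydroxy-1-oxo-8-[(2E)-2-methylbut-2-enoyloxy]germacra-4,7(11)-dien-12,6-olide | C/C=C(\C)C(=O)O[C@H]1C[C@@](C)(O)C(=O)CC/C(C)=C/[C@H]2OC(=O)C(COC(C)=O)=C12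
F7 | step 8 | trimethyl{[3-methyl-3-(trimethylstannyl)cyclopent-1-en-1-yl]oxy}silane (racemic) | C[Si](C)(C)OC1=CC(C)([Sn](C)(C)C)CC1
F8 | step 8 | (1S)-3-acetoxy-1-[2-acetoxy-4-(acetoxymethyl)-5-oxo-2,5-dihydrofuran-3-yl]but-3-en-1-yl (2E)-2-methylbut-2-enoate (acetal carbon as a mixture) | C/C=C(\C)C(=O)O[C@@H](CC(=C)OC(C)=O)C1=C(COC(C)=O)C(=O)OC1OC(C)=O
F9 | step 6 | [2-(tert-butyldimethylsilyl)-4-[(1S)-1-hydroxybut-3-yn-1-yl]furan-3-yl]methyl acetate | O[C@@H](CC#C)c1coc([Si](C)(C)C(C)(C)C)c1COC(C)=O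
F10 | step 6 | (1S)-1-[4-(acetoxymethyl)-5-(tert-butyldimethylsilyl)furan-3-yl]but-3-yn-1-yl (2E)-2-methylbut-2-enoate | C/C=C(\C)C(=O)O[C@@H](CC#C)c1coc([Si](C)(C)C(C)(C)C)c1COC(C)=O
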